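**Structural features**

The target is a C40 carotenoid in which a 22-carbon all-E chain (C7 to C7', methyls on C9, C13, C13', C9') joins two different trimethylcyclohexane rings. Locants follow carotenoid numbering, with primes on the diol half. Ring A (C1–C6) is a 3-hydroxy ring (C3 R) with a tetrasubstituted C5=C6 bond, and C6 is bonded to the sp carbon C7 of a C7≡C8 triple bond. Ring B (C1'–C6') is saturated and carries a trans-5',6'-diol: two contiguous fully substituted carbinol carbons (5'R,6'R), with C6' flanked by the quaternary C1' and bonded to the chain through the E C7'=C8' bond. C3 is separated from C5'/C6' by the whole chain, so the two ends have to be controlled independently. The C6' carbinol is tertiary and allylic to an octaene, so acid would ionise it (5,8-furanoid closure or dehydration). The C9=C10 bond next to the alkyne has no steric bias for E, because C8 carries no hydrogen, so its geometry has to be kept kinetically. The real difficulty is to create C6' with the chain cis to the C5' oxygen and to attach it to a non-symmetric polyene without exposing it to acid. The key step exploits the fact that both ring–chain bonds end on alkyne-type carbons: C7 is sp, and C6'(OH)–C7'=C8' is the reduction product of a propargylic alcohol. The whole C7–C7' segment is therefore a C2h-symmetric C22 diyne, and C6' can be made by adding it to a ring ketone whose only stereocentre is C5'.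

**Logic of the disconnections**

In one sentence: the magnesium acetylide of 19 adds under chelation control to 7, forming C6'–C7' and setting C6' from C5'. The rings are attached last to a preformed symmetric chain, not joined through the middle of the chain.

22 is cut at C6–C7 (ring sp2 to chain sp) into 21 and 11. This is the only bond to the hindered tetrasubstituted ring alkene, and C3 arrives ready-made in 11. The gain is that ring A and its stereocentre leave the problem. The demand is a Pd/Cu coupling of a hindered enol triflate that tolerates three free hydroxyls and stays non-acidic.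

21 is traced to 20 without a C–C cut: the E C7'=C8' allylic tertiary alcohol is the retron of a propargylic alcohol. This makes both chain termini alkynes. The demand is a hydroxyl-directed trans reduction that acts only at C7'≡C8' and spares the remote terminal alkyne and seven conjugated double bonds.

20 is cut at C6'–C7' into 19 and 7 (key disconnection). C6' is a carbinol carbon, so the bond is an acetylide-to-ketone bond. The gain is large: a C31 compound with two contiguous tetrasubstituted stereocentres becomes an achiral C2h hydrocarbon and a C9 ketone with one stereocentre. The demand is facial selectivity (alkynyl cis to the C5' oxygen) and mono-addition to a symmetric diyne.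

19 is cut at both C11=C12-type double bonds into 17 and two molecules of 16 (through 18). Because 19 is symmetric, both bonds come from one reagent in one operation and no desymmetrisation of 17 is needed. The demand is an E-selective olefination that does not equilibrate the C9=C10-type bonds, and capped alkynes during the anion chemistry.

16 goes back through 15 and 14 to 12 by C–P, C–Br and C–Si changes. The E trisubstituted double bond is bought. The demand is substitution at the primary allylic carbon without transposition.

7 is traced to 5 by cleaving C6'=CH2, and 5 through 3 and 2 to 1. C5' is set by asymmetric epoxidation of an allylic alcohol, whose facial sense is highly predictable. The hydroxymethyl carbon is only a handle and is excised. The demand is that the C5'–O bond is never broken after step 1.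

11 is traced through 9 to 8 at the C–OTf bond. C3 comes from the chiral pool. The demand is enolisation towards the methyl-bearing α-carbon only (the other is quaternary); the methyl stereocentre is erased on purpose.

**Other disconnections considered**

Alternative 1: Cut C11=C12 and C11'=C12' (C15 + C10 + C15, the first route that comes to mind). Forward: two successive Wittig reactions of 17, with the acetylenic phosphonium salt A1 and with the diol phosphonium salt A2. Ground for preferring the chosen plan: A2 has to be made from a tertiary, dienylic carbinol under the acidic conditions of phosphonium salt formation, where C6' ionises. The diol would therefore have to be masked, which brings back the problem of Alternative 2. In addition, 17 must be desymmetrised by two different olefinations, and the labile carbinol is carried through every polyene-forming step instead of arriving last.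

Alternative 2: Cut the C6'–O bond of water; make the (5'R,6'S)-5',6'-epoxide A3 and hydrolyse it late. Forward key step: acid-catalysed epoxide opening at C6' with inversion. Ground: the protonated epoxide opens at C6' to a cation delocalised over the octaene. Nothing in the substrate then directs water to C6' from the required face, and the C5' oxygen can close onto C8' (furanoid) faster than water arrives. The epoxide also has to be set by the same asymmetric epoxidation, so no steps are saved.

Alternative 3: Cut C8–C9 and C8'–C9' (two sp–sp2 bonds). Forward key step: twofold Sonogashira coupling of the symmetric bis(vinyl iodide) A5 with the ethynyl diol A4 and the ring alkyne A6, then the same directed reduction. Ground: A4 can only be made stereo-securely by epoxide hydrolysis, and attack at the wrong epoxide carbon gives the mirror-image trans-diol, so any regiochemical leakage lowers enantiomeric purity instead of giving a separable diastereomer. A5 is an iodinated heptaene that needs an extra C4 iodo reagent. Two palladium couplings on polyenes replace one, and the route is about four steps longer. In the chosen plan C5' is fixed before C6' is made, so the only possible stereochemical error is a diastereomer.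

Key step: step 11

Remarks: (i) 1, 8, 12 and 17 are taken as purchasable (fragrance, vitamin and carotenoid intermediates). (ii) Metalated states (enolate, acetylide, phosphonate anion, aluminate) are treated as reagent states and carry no number.

Step 1
Reactants: 1 (2,6,6-trimethylcyclohex-1-en-1-yl)methanol
Product: 2 [(1R,6R)-2,2,6-trimethyl-7-oxabicyclo[4.1.0]heptan-1-yl]methanol
Conditions: Ti(OiPr)4 (10 mol %), D-(−)-DET (12 mol %), t-BuOOH (2 equiv), 4 Å MS, CH2Cl2, −20 °C
Reagents that add atoms: tert-butyl hydroperoxide, CC(C)(C)OO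
Why: Katsuki–Sharpless asymmetric epoxidation of a tetrasubstituted allylic alcohol; with D-(−)-tartrate the oxygen should go to the face that makes the methyl-bearing epoxide carbon (future C5') R, the mirror of the L-(+)-tartrate/geraniol case. The second epoxide centre is temporary.

Step 2
Reactants: 2 [(1R,6R)-2,2,6-trimethyl-7-oxabicyclo[4.1.0]heptan-1-yl]methanol
Product: 3 (1S,6R)-2,2,6-trimethyl-7-oxabicyclo[4.1.0]heptane-1-carbaldehyde
Conditions: TPAP (5 mol %), NMO (1.5 equiv), 4 Å MS, CH2Cl2, rt
Reagents that add atoms: none
Why: Ley–Griffith oxidation is neutral, so the acid-sensitive tetrasubstituted epoxide should survive. No stereocentre is touched (the C1 descriptor changes only because CHO outranks the epoxide carbon).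

Step 3
Reactants: 3 (1S,6R)-2,2,6-trimethyl-7-oxabicyclo[4.1.0]heptane-1-carbaldehyde
Product: 5 (1R)-1,3,3-trimethyl-2-methylidenecyclohexan-1-ol, via epoxy hydrazone 4 (not isolated)
Conditions: N2H4·H2O (2.5 equiv), AcOH (0.2 equiv), MeOH, 0 °C → rt
Reagents that add atoms: hydrazine hydrate, NN.O (its nitrogen enters intermediate 4 only and leaves as N2; none remains in 5)
Why: Wharton transposition: the hydrazone opens the epoxide to an allylic diazene that loses N2. The C–O bond at the methyl-bearing carbon is not broken (R retained) and the former aldehyde carbon becomes an exocyclic methylene.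

Step 4
Reactants: 5 (1R)-1,3,3-trimethyl-2-methylidenecyclohexan-1-ol
Product: 7 (2R)-2-hydroxy-2,6,6-trimethylcyclohexan-1-one, via spiro ozonide 6 (not isolated)
Conditions: O3, CH2Cl2, −78 °C; then Me2S, −78 °C → rt
Reagents that add atoms: ozone, [O-][O+]=O
Why: Ozonolysis of the 1,1-disubstituted alkene with reductive work-up; an osmium/periodate cleavage is avoided because it would pass through a vicinal triol and also cut the C5'–C6' bond. The tertiary stereocentre has no α-hydrogen and cannot epimerise.

Step 5
Reactants: 8 (4R,6R)-4-hydroxy-2,2,6-trimethylcyclohexan-1-one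
Product: 9 (4R,6R)-2,2,6-trimethyl-4-[(triethylsilyl)oxy]cyclohexan-1-one
Conditions: Et3SiCl, imidazole, DMF, 0 °C → rt
Reagents that add atoms: chlorotriethylsilane, CC[Si](Cl)(CC)CC
Why: Standard silylation of the secondary alcohol, so that enolisation needs one equivalent of base and no alkoxide competes for the triflating agent.

Step 6
Reactants: 9 (4R,6R)-2,2,6-trimethyl-4-[(triethylsilyl)oxy]cyclohexan-1-one
Product: 11 (4R)-4-hydroxy-2,6,6-trimethylcyclohex-1-en-1-yl trifluoromethanesulfonate, via silyl ether triflate 10 (not isolated)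
Conditions: LDA, THF, −78 → 0 °C; PhNTf2, −78 °C → rt; then 1 M HCl, THF–MeOH, rt
Reagents that add atoms: N-phenylbis(trifluoromethanesulfonimide), FC(F)(F)S(=O)(=O)N(c1ccccc1)S(=O)(=O)C(F)(F)F
Why: Only the methyl-bearing α-carbon can be deprotonated, so the enolate is regiodefined and O-triflation gives the tetrasubstituted enol triflate. The methyl stereocentre is erased on purpose and C4 (future C3, R) is untouched. Dilute acid then removes the silyl group without affecting the vinyl triflate.

Step 7
Reactants: 12 (2E)-3-methylpent-2-en-4-yn-1-ol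
Product: 14 (2E)-3-methyl-5-(trimethylsilyl)pent-2-en-4-yn-1-ol, via bis-silyl ether 13 (not isolated)
Conditions: n-BuLi (2.1 equiv), THF, −78 °C; Me3SiCl (2.2 equiv), −78 → 0 °C; then 1 M HCl, rt
Reagents that add atoms: chlorotrimethylsilane, C[Si](C)(C)Cl
Why: Double deprotonation (O–H and ≡C–H) and bis-silylation; the O–Si bond is hydrolysed on acidic work-up while the C–Si bond stays, capping the alkyne for step 10.

Step 8
Reactants: 14 (2E)-3-methyl-5-(trimethylsilyl)pent-2-en-4-yn-1-ol
Product: 15 [(3E)-5-bromo-3-methylpent-3-en-1-yn-1-yl]trimethylsilane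
Conditions: CBr4, PPh3, CH2Cl2, 0 °C
Reagents that add atoms: tetrabromomethane, BrC(Br)(Br)Br
Why: Appel bromination is an SN2 reaction at the primary allylic carbon under neutral conditions, so the E geometry and the silylalkyne should be kept.

Step 9
Reactants: 15 [(3E)-5-bromo-3-methylpent-3-en-1-yn-1-yl]trimethylsilane
Product: 16 diethyl [(2E)-3-methyl-5-(trimethylsilyl)pent-2-en-4-yn-1-yl]phosphonate
Conditions: P(OEt)3 (neat), 100 °C
Reagents that add atoms: triethyl phosphite, CCOP(OCC)OCC
Why: Michaelis–Arbuzov reaction of a reactive primary allylic bromide; no stereochemical change.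

Step 10
Reactants: 16 diethyl [(2E)-3-methyl-5-(trimethylsilyl)pent-2-en-4-yn-1-yl]phosphonate; 17 (2E,4E,6E)-2,7-dimethylocta-2,4,6-trienedial
Product: 19 (all-E)-3,7,12,16-tetramethyloctadeca-3,5,7,9,11,13,15-heptaene-1,17-diyne, via bis-silyl heptaenediyne 18 (not isolated)
Conditions: 16 (2.2 equiv), NaHMDS (2.2 equiv), THF, −78 °C; 17, −78 → 0 °C; then K2CO3 (cat.), MeOH, rt; dark, Ar
Reagents that add atoms: none
Why: Twofold Horner–Wadsworth–Emmons olefination of the symmetric dialdehyde with the allylic phosphonate anion should form both new disubstituted double bonds E. Deprotonation and addition at −78 °C keep the alkyne-flanked trisubstituted double bonds under kinetic control. Catalytic methanolysis then removes both alkynyl silyl groups in the same flask.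

Step 11
Reactants: 19 (all-E)-3,7,12,16-tetramethyloctadeca-3,5,7,9,11,13,15-heptaene-1,17-diyne; 7 (2R)-2-hydroxy-2,6,6-trimethylcyclohexan-1-one
Product: 20 (1S,2R)-2,6,6-trimethyl-1-[(all-E)-3,7,12,16-tetramethyloctadeca-3,5,7,9,11,13,15-heptaene-1,17-diyn-1-yl]cyclohexane-1,2-diol
Conditions: 19 (3 equiv), EtMgBr (2.1 equiv), THF, 0 → 40 °C; then 7 (1 equiv), PhMe, −20 °C → rt; aq. NH4Cl; dark
Reagents that add atoms: none
Why: Chelation-controlled 1,2-addition of an alkynylmagnesium bromide to an α-hydroxy ketone (the cyclic-model Grignard addition, with the acetylide type long used for trimethylcyclohexanones in polyene chemistry). The first equivalent of acetylide deprotonates 7, and in the resulting bromomagnesium alkoxide the metal bridges O5' and the carbonyl oxygen in a five-membered chelate, which holds the C5'–O bond in the carbonyl plane (equatorial) and activates the ketone. The C5' methyl is thereby forced axial, on the same face as the axial methyl of C1', so that face is closed and the linear nucleophile should enter along the axial trajectory on the other face. The new C6'–C7' bond is then cis to O5' and anti to the C5' methyl, which is the trans-5',6'-diol: C6' is set by C5' alone (1,2-relay; S by CIP in 20 because the alkynyl group outranks C1', 6'R after step 12). No ring is closed. Chemoselectivity should not be an issue because 7 has no α-hydrogen to enolise and the polyene is inert to alkynyl Grignard reagents; mono- versus bis-addition is handled by the threefold excess of the symmetric diyne, which is non-polar, separates easily from the diol 20 and can be recycled. Since 20 has only the two ring stereocentres, any cis-diol from a non-chelated pathway is a diastereomer that can be removed here, before the third stereocentre arrives. The step turns an achiral C2h hydrocarbon and a C9 ketone into the complete diol half with both tetrasubstituted carbinol centres in place.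

Step 12
Reactants: 20 (1S,2R)-2,6,6-trimethyl-1-[(all-E)-3,7,12,16-tetramethyloctadeca-3,5,7,9,11,13,15-heptaene-1,17-diyn-1-yl]cyclohexane-1,2-diol
Product: 21 (1R,2R)-2,6,6-trimethyl-1-[(all-E)-3,7,12,16-tetramethyloctadeca-1,3,5,7,9,11,13,15-octaen-17-yn-1-yl]cyclohexane-1,2-diol
Conditions: Red-Al (5 equiv), THF, 0 °C → rt; aq. Rochelle salt
Reagents that add atoms: none
Why: Hydroxyl-directed trans-hydroalumination: the C6' aluminium alkoxide delivers hydride to C7' and the vinylaluminium at C8' is protonated with retention on work-up, giving the E alkene. The terminal alkyne is masked as its alkynylaluminate and the polyene has no directing group. The C6' descriptor changes from S to R without any change at that centre.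

Step 13
Reactants: 21 (1R,2R)-2,6,6-trimethyl-1-[(all-E)-3,7,12,16-tetramethyloctadeca-1,3,5,7,9,11,13,15-octaen-17-yn-1-yl]cyclohexane-1,2-diol; 11 (4R)-4-hydroxy-2,6,6-trimethylcyclohex-1-en-1-yl trifluoromethanesulfonate
Product: 22 the target, (3R,5'R,6'R)-7,8-didehydro-5',6'-dihydro-β,β-carotene-3,5',6'-triol
Conditions: Pd(PPh3)4 (10 mol %), CuI (20 mol %), i-Pr2NH, THF (degassed), rt → 40 °C, dark
Reagents that add atoms: none
Why: Sonogashira coupling of a cyclohexenyl triflate with a terminal enyne, a known reaction for trimethylcyclohexenyl triflates. Amine base and mild temperature spare the tertiary allylic carbinol, the free hydroxyls need no protection, and no stereocentre or double bond is touched.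

**Compound list**

1 | (2,6,6-trimethylcyclohex-1-en-1-yl)methanol (β-cyclogeraniol) | CC1=C(CO)C(C)(C)CCC1 | starting material
2 | [(1R,6R)-2,2,6-trimethyl-7-oxabicyclo[4.1.0]heptan-1-yl]methanol | OC[C@@]12O[C@]1(C)CCCC2(C)C | intermediate
3 | (1S,6R)-2,2,6-trimethyl-7-oxabicyclo[4.1.0]heptane-1-carbaldehyde | O=C[C@@]12O[C@]1(C)CCCC2(C)C | intermediate
4 | hydrazone of 3 (epoxy hydrazone, C=N geometry not defined) | NN=C[C@@]12O[C@]1(C)CCCC2(C)C | intermediate (not isolated)
5 | (1R)-1,3,3-trimethyl-2-methylidenecyclohexan-1-ol | C[C@@]1(O)CCCC(C)(C)C1=C | intermediate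
6 | (6R)-6,10,10-trimethyl-1,2,4-trioxaspiro[4.5]decan-6-ol (secondary ozonide, both spiro epimers) | C[C@@]1(O)CCCC(C)(C)C12OCOO2 | intermediate (not isolated)
7 | (2R)-2-hydroxy-2,6,6-trimethylcyclohexan-1-one | C[C@@]1(O)CCCC(C)(C)C1=O | intermediate
8 | (4R,6R)-4-hydroxy-2,2,6-trimethylcyclohexan-1-one ((4R,6R)-actinol) | C[C@@H]1C[C@@H](O)CC(C)(C)C1=O | starting material
9 | (4R,6R)-2,2,6-trimethyl-4-[(triethylsilyl)oxy]cyclohexan-1-one | C[C@@H]1C[C@@H](O[Si](CC)(CC)CC)CC(C)(C)C1=O | intermediate
10 | (4R)-2,6,6-trimethyl-4-[(triethylsilyl)oxy]cyclohex-1-en-1-yl trifluoromethanesulfonate | CC1=C(OS(=O)(=O)C(F)(F)F)C(C)(C)C[C@H](O[Si](CC)(CC)CC)C1 | intermediate (not isolated)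
11 | (4R)-4-hydroxy-2,6,6-trimethylcyclohex-1-en-1-yl trifluoromethanesulfonate | CC1=C(OS(=O)(=O)C(F)(F)F)C(C)(C)C[C@H](O)C1 | intermediate
12 | (2E)-3-methylpent-2-en-4-yn-1-ol | C#C/C(C)=C/CO | starting material
13 | trimethyl{[(2E)-3-methyl-5-(trimethylsilyl)pent-2-en-4-yn-1-yl]oxy}silane | C[Si](C)(C)C#C/C(C)=C/CO[Si](C)(C)C | intermediate (not isolated)
14 | (2E)-3-methyl-5-(trimethylsilyl)pent-2-en-4-yn-1-ol | C[Si](C)(C)C#C/C(C)=C/CO | intermediate
15 | [(3E)-5-bromo-3-methylpent-3-en-1-yn-1-yl]trimethylsilane | C[Si](C)(C)C#C/C(C)=C/CBr | intermediate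
16 | diethyl [(2E)-3-methyl-5-(trimethylsilyl)pent-2-en-4-yn-1-yl]phosphonate | C[Si](C)(C)C#C/C(C)=C/CP(=O)(OCC)OCC | intermediate
17 | (2E,4E,6E)-2,7-dimethylocta-2,4,6-trienedial | O=C/C(C)=C/C=C/C=C(C)/C=O | starting material
18 | (3E,5E,7E,9E,11E,13E,15E)-3,7,12,16-tetramethyl-1,18-bis(trimethylsilyl)octadeca-3,5,7,9,11,13,15-heptaene-1,17-diyne | C[Si](C)(C)C#C/C(C)=C/C=C/C(C)=C/C=C/C=C(C)/C=C/C=C(C)/C#C[Si](C)(C)C | intermediate (not isolated)
19 | (3E,5E,7E,9E,11E,13E,15E)-3,7,12,16-tetramethyloctadeca-3,5,7,9,11,13,15-heptaene-1,17-diyne | C#C/C(C)=C/C=C/C(C)=C/C=C/C=C(C)/C=C/C=C(C)/C#C | intermediate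
20 | (1S,2R)-2,6,6-trimethyl-1-[(3E,5E,7E,9E,11E,13E,15E)-3,7,12,16-tetramethyloctadeca-3,5,7,9,11,13,15-heptaene-1,17-diyn-1-yl]cyclohexane-1,2-diol | C#C/C(C)=C/C=C/C(C)=C/C=C/C=C(C)/C=C/C=C(C)/C#C[C@@]1(O)C(C)(C)CCC[C@@]1(C)O | intermediate
21 | (1R,2R)-2,6,6-trimethyl-1-[(1E,3E,5E,7E,9E,11E,13E,15E)-3,7,12,16-tetramethyloctadeca-1,3,5,7,9,11,13,15-octaen-17-yn-1-yl]cyclohexane-1,2-diol | C#C/C(C)=C/C=C/C(C)=C/C=C/C=C(C)/C=C/C=C(C)/C=C/[C@@]1(O)C(C)(C)CCC[C@@]1(C)O | intermediate
22 | (3R,5'R,6'R)-7,8-didehydro-5',6'-dihydro-β,β-carotene-3,5',6'-triol (all-E) | CC1=C(C#C/C(C)=C/C=C/C(C)=C/C=C/C=C(C)/C=C/C=C(C)/C=C/[C@@]2(O)C(C)(C)CCC[C@@]2(C)O)C(C)(C)C[C@H](O)C1 | target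

**Step count and risks**

Total: 13 steps. Longest linear sequence: 7 steps (steps 7–13 from 12, or steps 1–4 and 11–13 from 1).

Step 11 (key step). The most likely failure is loss of facial control. If part of the addition runs through a non-chelated conformer with the C5' oxygen axial, the acetylide enters anti to that oxygen and the cis-diol forms. The THF needed to dissolve the heptaenediyne weakens the chelate, and the hindered, alkoxide-bearing carbonyl reacts slowly, which gives that pathway time to compete. Fallback, from 7 and 12, back to the route at 20: the C6'–C7' bond is made first on the C6 enynol. At that stage a non-coordinating solvent, added MgBr2·OEt2, a large excess of the cheap nucleophile and crystallisation of the diastereomers are all available, none of which the heptaene allows.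
- The bis(bromomagnesium) derivative of 12 adds to the bromomagnesium alkoxide of 7 to give (1S,2R)-1-[(3E)-5-hydroxy-3-methylpent-3-en-1-yn-1-yl]-2,6,6-trimethylcyclohexane-1,2-diol F1.
- Appel bromination of the primary allylic hydroxyl gives (1S,2R)-1-[(3E)-5-bromo-3-methylpent-3-en-1-yn-1-yl]-2,6,6-trimethylcyclohexane-1,2-diol F2.
- Arbuzov reaction gives diethyl [(2E)-5-[(1S,2R)-1,2-dihydroxy-2,6,6-trimethylcyclohexyl]-3-methylpent-2-en-4-yn-1-yl]phosphonate F3.
- Its trianion (NaHMDS) olefinates one aldehyde of excess 17 to (2E,4E,6E,8E,10E)-13-[(1S,2R)-1,2-dihydroxy-2,6,6-trimethylcyclohexyl]-2,7,11-trimethyltrideca-2,4,6,8,10-pentaen-12-ynal F4.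
- A second Horner–Wadsworth–Emmons reaction with 16 gives (1S,2R)-2,6,6-trimethyl-1-[(all-E)-3,7,12,16-tetramethyl-18-(trimethylsilyl)octadeca-3,5,7,9,11,13,15-heptaene-1,17-diyn-1-yl]cyclohexane-1,2-diol F5.
- K2CO3/MeOH returns 20.

This gives up the ring-last order but keeps the stereochemical relay.

Step 13. The most likely failure is slow oxidative addition at the tetrasubstituted, doubly flanked enol triflate, so that copper-mediated homocoupling and slow decomposition of 21 win. Fallback, from 19 and 11, back at 22: the hindered coupling is moved to the front of the union sequence, onto the robust hydrocarbon 19 used in excess, where homocoupling and heating are tolerable.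
- Sonogashira coupling of 19 with 11 gives (1R)-3,5,5-trimethyl-4-[(all-E)-3,7,12,16-tetramethyloctadeca-3,5,7,9,11,13,15-heptaene-1,17-diyn-1-yl]cyclohex-3-en-1-ol F6.
- Its bromomagnesium acetylide (an extra equivalent of EtMgBr for the ring hydroxyl) adds to 7 as in step 11 to give (1S,2R)-1-[(all-E)-18-[(4R)-4-hydroxy-2,6,6-trimethylcyclohex-1-en-1-yl]-3,7,12,16-tetramethyloctadeca-3,5,7,9,11,13,15-heptaene-1,17-diyn-1-yl]-2,6,6-trimethylcyclohexane-1,2-diol F7.
- Red-Al as in step 12 reduces only the alkyne next to the carbinol and gives 22.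

Step 12. The most likely failure is hydride transfer into the conjugated system beyond C7'≡C8', or a sluggish reaction at the congested tertiary alkoxide that leads to over-reduction on warming. Fallback, from 19 (with 7), back at 21: C7'=C8' is brought in as an alkene, so no alkyne is reduced.
- Hydrozirconation of one terminus of excess 19 with Cp2Zr(H)Cl followed by iodine gives (1E,3E,5E,7E,9E,11E,13E,15E)-1-iodo-3,7,12,16-tetramethyloctadeca-1,3,5,7,9,11,13,15-octaen-17-yne F8.
- Deprotonation of the remaining alkyne (LiHMDS), iodine–lithium exchange (t-BuLi, −78 °C), transmetalation to cerium and addition to the lithium alkoxide of 7 give 21 directly.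

Step 3. The most likely failure is a low-yielding Wharton transposition, through azine formation and competing fragmentation of the diazene at a fully substituted epoxide. Fallback, from 2, back at 5: reductive elimination replaces the hydrazone chemistry.
- I2, PPh3 and imidazole convert 2 into (1S,6R)-1-(iodomethyl)-2,2,6-trimethyl-7-oxabicyclo[4.1.0]heptane F9.
- Zinc dust in refluxing ethanol inserts into the C–I bond and opens the epoxide by β-elimination to give 5; the C5'–O bond is again untouched.

**Further compounds**

F1 | step 11 | (1S,2R)-1-[(3E)-5-hydroxy-3-methylpent-3-en-1-yn-1-yl]-2,6,6-trimethylcyclohexane-1,2-diol | OC/C=C(C)/C#C[C@@]1(O)C(C)(C)CCC[C@@]1(C)O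
F2 | step 11 | (1S,2R)-1-[(3E)-5-bromo-3-methylpent-3-en-1-yn-1-yl]-2,6,6-trimethylcyclohexane-1,2-diol | BrC/C=C(C)/C#C[C@@]1(O)C(C)(C)CCC[C@@]1(C)O
F3 | step 11 | diethyl [(2E)-5-[(1S,2R)-1,2-dihydroxy-2,6,6-trimethylcyclohexyl]-3-methylpent-2-en-4-yn-1-yl]phosphonate | CCOP(=O)(OCC)C/C=C(C)/C#C[C@@]1(O)C(C)(C)CCC[C@@]1(C)O
F4 | step 11 | (2E,4E,6E,8E,10E)-13-[(1S,2R)-1,2-dihydroxy-2,6,6-trimethylcyclohexyl]-2,7,11-trimethyltrideca-2,4,6,8,10-pentaen-12-ynal | O=C/C(C)=C/C=C/C=C(C)/C=C/C=C(C)/C#C[C@@]1(O)C(C)(C)CCC[C@@]1(C)O
F5 | step 11 | (1S,2R)-2,6,6-trimethyl-1-[(3E,5E,7E,9E,11E,13E,15E)-3,7,12,16-tetramethyl-18-(trimethylsilyl)octadeca-3,5,7,9,11,13,15-heptaene-1,17-diyn-1-yl]cyclohexane-1,2-diol | C[Si](C)(C)C#C/C(C)=C/C=C/C(C)=C/C=C/C=C(C)/C=C/C=C(C)/C#C[C@@]1(O)C(C)(C)CCC[C@@]1(C)O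
F6 | step 13 | (1R)-3,5,5-trimethyl-4-[(3E,5E,7E,9E,11E,13E,15E)-3,7,12,16-tetramethyloctadeca-3,5,7,9,11,13,15-heptaene-1,17-diyn-1-yl]cyclohex-3-en-1-ol | CC1=C(C#C/C(C)=C/C=C/C(C)=C/C=C/C=C(C)/C=C/C=C(C)/C#C)C(C)(C)C[C@H](O)C1
F7 | step 13 | (1S,2R)-1-[(3E,5E,7E,9E,11E,13E,15E)-18-[(4R)-4-hydroxy-2,6,6-trimethylcyclohex-1-en-1-yl]-3,7,12,16-tetramethyloctadeca-3,5,7,9,11,13,15-heptaene-1,17-diyn-1-yl]-2,6,6-trimethylcyclohexane-1,2-diol | CC1=C(C#C/C(C)=C/C=C/C(C)=C/C=C/C=C(C)/C=C/C=C(C)/C#C[C@@]2(O)C(C)(C)CCC[C@@]2(C)O)C(C)(C)C[C@H](O)C1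
F8 | step 12 | (1E,3E,5E,7E,9E,11E,13E,15E)-1-iodo-3,7,12,16-tetramethyloctadeca-1,3,5,7,9,11,13,15-octaen-17-yne | I/C=C/C(C)=C/C=C/C(C)=C/C=C/C=C(C)/C=C/C=C(C)/C#C
F9 | step 3 | (1S,6R)-1-(iodomethyl)-2,2,6-trimethyl-7-oxabicyclo[4.1.0]heptane | IC[C@@]12O[C@]1(C)CCCC2(C)C
A1 | alternative 1 | [(2E)-5-[(4R)-4-hydroxy-2,6,6-trimethylcyclohex-1-en-1-yl]-3-methylpent-2-en-4-yn-1-yl]triphenylphosphonium bromide | CC1=C(C#C/C(C)=C/C[P+](c2ccccc2)(c2ccccc2)c2ccccc2)C(C)(C)C[C@H](O)C1.[Br-]
A2 | alternative 1 | [(2E,4E)-5-[(1R,2R)-1,2-dihydroxy-2,6,6-trimethylcyclohexyl]-3-methylpenta-2,4-dien-1-yl]triphenylphosphonium bromide | [Br-].c1ccc(cc1)[P+](c1ccccc1)(c1ccccc1)C/C=C(C)/C=C/[C@@]1(O)C(C)(C)CCC[C@@]1(C)O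
A3 | alternative 2 | (3R,5'R,6'S)-5',6'-epoxy-7,8-didehydro-5',6'-dihydro-β,β-caroten-3-ol | CC1=C(C#C/C(C)=C/C=C/C(C)=C/C=C/C=C(C)/C=C/C=C(C)/C=C/[C@@]23O[C@]2(C)CCCC3(C)C)C(C)(C)C[C@H](O)C1
A4 | alternative 3 | (1S,2R)-1-ethynyl-2,6,6-trimethylcyclohexane-1,2-diol | C#C[C@@]1(O)C(C)(C)CCC[C@@]1(C)O
A5 | alternative 3 | (2E,4E,6E,8E,10E,12E,14E)-2,15-diiodo-6,11-dimethylhexadeca-2,4,6,8,10,12,14-heptaene | I/C(C)=C/C=C/C(C)=C/C=C/C=C(C)/C=C/C=C(C)/I
A6 | alternative 3 | (1R)-4-ethynyl-3,5,5-trimethylcyclohex-3-en-1-ol | CC1=C(C#C)C(C)(C)C[C@H](O)C1
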